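**Strategy.** Everything rests on C6, the aminal CH shared by the ketopiperazine and the cyclic guanidine. C6 sits at the aldehyde oxidation level, and its two nitrogens, the pyrrole N and N7, are both anchored to the neighbouring quaternary carbon C10. Cutting both C6–N bonds gives a 2-formylpyrrolidine. Its C2 (= C10, R) also carries an N-Boc-N'-methylguanidine, and its ring nitrogen carries the 4,5-dibromopyrrole-2-carbonyl group. In the forward direction dilute acid condenses this aldehyde with the two N–H groups, closing both rings and setting C6 in one operation. C10 comes from L-proline by stereoretentive silyloxymethylation and a Hofmann rearrangement that replaces the original carboxyl carbon by N9.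

Key step: step 11

**Numbering and assumption:** phakellin numbering is used (C6 aminal CH, N7 NMe, C8 guanidine carbon, N9, C10 quaternary aminal carbon). By CIP analysis the target is (6S,10R), a cis-fused tetracycle. Aldehyde 20 is assumed to equilibrate with cyclic hemiaminal forms and is therefore used crude.

**Design choices**
- **Order of N9 introduction.** N9 is introduced by a C→N rearrangement only after the pyrrolidine nitrogen is acylated. A C10 aminal with a free ring N–H could expel its nitrogen substituent and lose the stereocentre.
- **Choice of proline enantiomer.** The carboxyl carbon becomes N9 and the added carbon becomes C6, both with retention, so (10R) maps onto natural L-proline.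
- **Oxidation level of C6.** C6 stays at the alcohol level until the guanidine is in place, because an ester there would lactamise with the NHMe group.
- **Protection of the C–Br bonds.** No reductive or hydrogenolytic step follows the introduction of the bromines.
- **Boc versus acid.** Boc is kept for a trivial last step, so the key step uses dilute acid and has an acid-free fallback.

**Step 1**
Reactants: 1 L-proline; 2 pivalaldehyde
Product: 3 (3R,7aS)-3-tert-butyltetrahydro-1H,3H-pyrrolo[1,2-c]oxazol-1-one (bicyclic N,O-acetal; tert-butyl cis to H-7a)
Conditions: TFA (cat.), pentane, reflux, Dean–Stark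
Reagents that add atoms: none
Why: Azeotropic N,O-acetalisation that opens a self-regeneration-of-stereocentres sequence: the bicycle forms as one diastereomer because the tert-butyl group takes the convex face, cis to H-7a, and this new acetal centre (R) stores the configuration of proline.

**Step 2**
Reactants: 3 bicyclic N,O-acetal; 4 (triisopropylsiloxy)methyl chloride (TOM-Cl)
Product: 6 (3R,7aR)-3-tert-butyl-7a-{[(triisopropylsilyl)oxy]methyl}tetrahydro-1H,3H-pyrrolo[1,2-c]oxazol-1-one, via lithium enolate 5 (not isolated)
Conditions: LDA (commercial solution), THF, −78 °C; then 4, −78 → −30 °C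
Reagents that add atoms: LDA, [Li+].CC(C)[N-]C(C)C (lithium of enolate 5 only)
Why: Alkylation of the chiral lithium enolate with a reactive chloromethyl ether: the electrophile enters on the convex face, syn to tert-butyl, where the hydrogen stood, so the quaternary centre (future C10) is set with overall retention under control of the acetal centre and the future C6 arrives as a TIPS-protected CH2OH group.

**Step 3**
Reactants: 6 alkylated bicyclic lactone
Product: 7 (R)-2-{[(triisopropylsilyl)oxy]methyl}pyrrolidine-2-carboxylic acid
Conditions: SiO2, MeOH/H2O, rt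
Reagents that add atoms: none
Why: Hydrolysis of the N,O-acetal on silica, which runs through the ring-opened iminium carboxylate so that the oxygen of the water leaves in pivalaldehyde; the near-neutral medium spares the TIPS ether and the quaternary centre has no way to epimerise.

**Step 4**
Reactants: 7 quaternary amino acid; 8 4,5-dibromo-2-(trichloroacetyl)pyrrole
Product: 9 (R)-1-(4,5-dibromo-1H-pyrrole-2-carbonyl)-2-{[(triisopropylsilyl)oxy]methyl}pyrrolidine-2-carboxylic acid
Conditions: Et3N, DMF, 50 °C; acidic work-up
Reagents that add atoms: none
Why: Haloform-type acyl transfer from the trichloromethyl ketone to the secondary amine, the standard way to make bromopyrrole carboxamides; it is run while C2 still bears only carbon substituents, so that no aminal with a free ring N–H ever has to be handled.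

**Step 5**
Reactants: 9 N-acyl amino acid
Product: 11 (R)-1-(4,5-dibromo-1H-pyrrole-2-carbonyl)-2-{[(triisopropylsilyl)oxy]methyl}pyrrolidine-2-carboxamide, via acyl imidazole 10 (not isolated)
Conditions: CDI, THF, rt; then NH3 (g), 0 °C → rt
Reagents that add atoms: ammonia, N; 1,1'-carbonyldiimidazole, O=C(n1ccnc1)n1ccnc1 (imidazolyl group of 10 only)
Why: Carboxyl activation as the acyl imidazole followed by ammonolysis; the centre has no α-hydrogen and cannot racemise through any activated form, and ammonia is small enough to reach the hindered carbonyl.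

**Step 6**
Reactants: 11 primary amide
Product: 13 (R)-(2-amino-2-{[(triisopropylsilyl)oxy]methyl}pyrrolidin-1-yl)(4,5-dibromo-1H-pyrrol-2-yl)methanone trifluoroacetate, via isocyanate 12 (not isolated)
Conditions: PhI(OCOCF3)2, MeCN/H2O, 0 °C → rt
Reagents that add atoms: [bis(trifluoroacetoxy)iodo]benzene, FC(F)(F)C(=O)OI(OC(=O)C(F)(F)F)c1ccccc1 (trifluoroacetate counter-ion of 13)
Why: Hofmann rearrangement with an iodine(III) oxidant in acidic aqueous acetonitrile, the classical entry to monoacylated gem-diamines: the quaternary carbon migrates from C to N with retention, isocyanate 12 is hydrolysed with loss of CO2, and the amine is protonated at once, which prevents urea formation and ring-chain exchange at C10, while the electron-poor dibromoacylpyrrole and the TIPS ether should be left alone.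

**Step 7**
Reactants: 14 methyl isothiocyanate; 15 tert-butyl carbamate
Product: 16 tert-butyl N-(methylcarbamothioyl)carbamate (N-Boc-N'-methylthiourea)
Conditions: NaH, THF, 0 °C → rt; then AcOH
Reagents that add atoms: none
Why: Addition of the sodium salt of a carbamate to an isothiocyanate, a routine preparation of N-acylthioureas; no stereocentre is involved.

**Step 8**
Reactants: 13 amine trifluoroacetate; 16 N-Boc-N'-methylthiourea
Product: 18 tert-butyl N-{N'-[(R)-1-(4,5-dibromo-1H-pyrrole-2-carbonyl)-2-{[(triisopropylsilyl)oxy]methyl}pyrrolidin-2-yl]-N-methylcarbamimidoyl}carbamate, via N-Boc-N'-methylcarbodiimide 17 (not isolated)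
Conditions: EDCI, i-Pr2NEt, DMF, 0 °C → rt
Reagents that add atoms: none
Why: Carbodiimide-promoted guanylation: EDCI desulfurises 16 to the small and very electrophilic carbodiimide 17, to which the primary amine adds as soon as the base releases it from its salt, so the free aminal has a short lifetime and C10 is not touched.

**Step 9**
Reactants: 18 TIPS-protected Boc-methylguanidine
Product: 19 tert-butyl N-{N'-[(R)-1-(4,5-dibromo-1H-pyrrole-2-carbonyl)-2-(hydroxymethyl)pyrrolidin-2-yl]-N-methylcarbamimidoyl}carbamate
Conditions: TBAF, AcOH, THF, 0 °C → rt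
Reagents that add atoms: none
Why: Fluoride-induced silyl ether cleavage, buffered with acetic acid so that no free alkoxide meets the Boc-guanidine; C–Br bonds, the aminal and the carbamate are inert to fluoride.

**Step 10**
Reactants: 19 guanidino alcohol
Product: 20 tert-butyl N-{N'-[(R)-1-(4,5-dibromo-1H-pyrrole-2-carbonyl)-2-formylpyrrolidin-2-yl]-N-methylcarbamimidoyl}carbamate (the prolinal precursor)
Conditions: Dess–Martin periodinane, CH2Cl2, 0 °C → rt; used crude
Reagents that add atoms: none
Why: Dess–Martin oxidation under neutral conditions stops cleanly at the aldehyde, which has no α-hydrogen and therefore can neither enolise nor epimerise; C6 is raised to the aldehyde level only now because an ester at C6 would lactamise with the NHMe group.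

**Step 11**
Reactants: 20 prolinal precursor
Product: 23 N-Boc-(−)-7-N-methyldibromophakellin (6S,10R), via carbinolamine 21 (not isolated), via C6 cation 22 (not isolated)
Conditions: CSA (1.3 equiv), 4 Å MS, CH2Cl2 (5 mM), 0 °C → rt
Reagents that add atoms: none
Why: The pyrrole N–H adds reversibly to the strongly electrophilic, non-enolisable aldehyde to give carbinolamine 21 as both C6 epimers, acid removes water from either epimer to give the same planar cation 22, and the NHMe nitrogen of the guanidine adds to C6 and loses its proton. The closest known chemistry is N-acyliminium-type aminal formation: spontaneous carbinolamine closure of N-(pyrrol-2-ylcarbonyl)prolinals and acid-induced replacement of such a hydroxyl by a tethered nitrogen. The ketopiperazine closes 6-exo-trig on the C=O group and the imidazoline closes 5-exo-trig on the C6=N+ bond. The only new stereocentre, C6, is dictated by C10, because N7 is held by N9 on one face of 22 and a five-membered ring across C6–C10 can only be cis-fused, so the epimer mixture converges on 6S. Within the guanidine the step needs closure by N7 and not by the exocyclic nitrogen, which the Boc group secures by turning that nitrogen into a non-nucleophilic carbamate; Boc should last because one equivalent of CSA is merely buffered by the basic acylguanidine and Boc acidolysis falls off steeply with acid concentration. At the pyrrole the step needs N- and not C3-attack, secured by the acidity of the N–H, by the deactivation of C3 through the flanking acyl and bromo groups and by the low temperature; the reverse order of the two additions would end in the same product.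

**Step 12**
Reactants: 23 N-Boc tetracycle
Product: 24 (−)-7-N-methyldibromophakellin (6S,10R)
Conditions: TFA/CH2Cl2 (1:1), 0 °C → rt; aq. Na2CO3 work-up
Reagents that add atoms: none
Why: Acidolysis of the tert-butyl carbamate with loss of isobutene and CO2; the guanidinium ion that forms deactivates both aminal carbons towards ionisation, so C6 and C10 keep their configuration and the C–Br bonds are untouched.

**Compound list**

1 | L-proline | OC(=O)[C@@H]1CCCN1 | starting material
2 | pivalaldehyde | CC(C)(C)C=O | starting material
3 | (3R,7aS)-3-tert-butyltetrahydro-1H,3H-pyrrolo[1,2-c]oxazol-1-one | CC(C)(C)[C@H]1OC(=O)[C@@H]2CCCN12 | intermediate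
4 | (triisopropylsiloxy)methyl chloride (TOM-Cl) | ClCO[Si](C(C)C)(C(C)C)C(C)C | starting material
5 | lithium enolate of 3 (acetal centre R) | CC(C)(C)[C@H]1OC([O-])=C2CCCN12.[Li+] | intermediate
6 | (3R,7aR)-3-tert-butyl-7a-{[(triisopropylsilyl)oxy]methyl}tetrahydro-1H,3H-pyrrolo[1,2-c]oxazol-1-one | CC(C)(C)[C@H]1OC(=O)[C@]2(CO[Si](C(C)C)(C(C)C)C(C)C)CCCN12 | intermediate
7 | (R)-2-{[(triisopropylsilyl)oxy]methyl}pyrrolidine-2-carboxylic acid | OC(=O)[C@]1(CO[Si](C(C)C)(C(C)C)C(C)C)CCCN1 | intermediate
8 | 4,5-dibromo-2-(trichloroacetyl)pyrrole | O=C(c1cc(Br)c(Br)[nH]1)C(Cl)(Cl)Cl | starting material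
9 | (R)-1-(4,5-dibromo-1H-pyrrole-2-carbonyl)-2-{[(triisopropylsilyl)oxy]methyl}pyrrolidine-2-carboxylic acid | OC(=O)[C@]1(CO[Si](C(C)C)(C(C)C)C(C)C)CCCN1C(=O)c1cc(Br)c(Br)[nH]1 | intermediate
10 | acyl imidazole of 9 (R) | O=C(n1ccnc1)[C@]1(CO[Si](C(C)C)(C(C)C)C(C)C)CCCN1C(=O)c1cc(Br)c(Br)[nH]1 | intermediate
11 | (R)-1-(4,5-dibromo-1H-pyrrole-2-carbonyl)-2-{[(triisopropylsilyl)oxy]methyl}pyrrolidine-2-carboxamide | NC(=O)[C@]1(CO[Si](C(C)C)(C(C)C)C(C)C)CCCN1C(=O)c1cc(Br)c(Br)[nH]1 | intermediate
12 | 2-isocyanato analogue of 11 (S by CIP, spatial arrangement unchanged) | O=C=N[C@]1(CO[Si](C(C)C)(C(C)C)C(C)C)CCCN1C(=O)c1cc(Br)c(Br)[nH]1 | intermediate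
13 | (R)-(2-amino-2-{[(triisopropylsilyl)oxy]methyl}pyrrolidin-1-yl)(4,5-dibromo-1H-pyrrol-2-yl)methanone trifluoroacetate | N[C@]1(CO[Si](C(C)C)(C(C)C)C(C)C)CCCN1C(=O)c1cc(Br)c(Br)[nH]1.OC(=O)C(F)(F)F | intermediate
14 | methyl isothiocyanate | CN=C=S | starting material
15 | tert-butyl carbamate | CC(C)(C)OC(N)=O | starting material
16 | N-Boc-N'-methylthiourea | CNC(=S)NC(=O)OC(C)(C)C | intermediate
17 | N-Boc-N'-methylcarbodiimide | CN=C=NC(=O)OC(C)(C)C | intermediate
18 | TIPS-protected (R)-Boc-methylguanidine | CNC(NC(=O)OC(C)(C)C)=N[C@]1(CO[Si](C(C)C)(C(C)C)C(C)C)CCCN1C(=O)c1cc(Br)c(Br)[nH]1 | intermediate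
19 | (R)-guanidino alcohol | CNC(NC(=O)OC(C)(C)C)=N[C@]1(CO)CCCN1C(=O)c1cc(Br)c(Br)[nH]1 | intermediate
20 | (R)-N-(4,5-dibromopyrrole-2-carbonyl)-2-(N-Boc-N'-methylguanidino)prolinal | CNC(NC(=O)OC(C)(C)C)=N[C@]1(C=O)CCCN1C(=O)c1cc(Br)c(Br)[nH]1 | intermediate
21 | tricyclic carbinolamine (pyrrole N–C6(OH); 10R; both C6 epimers) | CNC(NC(=O)OC(C)(C)C)=N[C@]12CCCN1C(=O)c1cc(Br)c(Br)n1C2O | intermediate
22 | C6 cation (pyrrole N=C6 iminium, 10R) | CNC(NC(=O)OC(C)(C)C)=N[C@]12CCCN1C(=O)C1=CC(Br)=C(Br)[N+]1=C2 | intermediate
23 | N-Boc-(−)-7-N-methyldibromophakellin (6S,10R) | CN1C(NC(=O)OC(C)(C)C)=N[C@]23CCCN2C(=O)c2cc(Br)c(Br)n2[C@H]13 | intermediate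
24 | (−)-7-N-methyldibromophakellin (6S,10R) | CN1C(N)=N[C@]23CCCN2C(=O)c2cc(Br)c(Br)n2[C@H]13 | target

**Step count.** Total: 12 steps (11 on the main line plus step 7 for reagent 16). Longest linear sequence: 11 steps (steps 1–6 and 8–12, from L-proline).

**The three steps most likely to fail**

1. **Step 11.**
   - Risk: ionisation at C6 may be too slow at an acid strength that Boc tolerates. Loss of the protecting group before ring closure would then erode the selectivity for N7. Slow C-alkylation at pyrrole C3 and intermolecular aminal formation are the other exits.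
   - Fallback (stepwise and free of Brønsted acid): it sets out from 20. A catalytic amount of Et3N in CH2Cl2 should drive the aldehyde fully into carbinolamine 21, which is now isolated. MsCl/Et3N at −20 °C then converts its hydroxyl into the C6 mesylate F1. This is the activation that dehydrates related carbinolamines having a hydrogen at C10. F1 has no β-hydrogen, so on warming it can only ionise and be captured by the neutral NHMe nitrogen. The route is rejoined at 23.

2. **Step 6.**
   - Risk: the iodine(III) reagent may attack the pyrrole, or the new acyl aminal may open hydrolytically during a slow reaction in aqueous acid.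
   - Fallback (non-oxidative Curtius route): it sets out from 9, which is activated with CDI to 10 as in step 5. Hydrazine hydrate in place of ammonia gives the acyl hydrazide F2. Nitrosation (t-BuONO, HCl in dioxane, −20 °C) gives the acyl azide F3 in an acidic medium in which the pyrrole N–H is not nucleophilic. Warming in toluene brings about the Curtius rearrangement with retention to isocyanate 12. Brief treatment with aqueous TFA in MeCN hydrolyses 12, and the route is rejoined at 13.

3. **Step 8.**
   - Risk: addition of the hindered, weakly basic amine to 17 may be slow. The free aminal would then have time for ring-chain exchange, with erosion of C10, or for capture by EDCI itself.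
   - Fallback (reversed polarity, with the hindered partner as electrophile): it sets out from 13. Thiophosgene with NaHCO3 in CH2Cl2/H2O gives the isothiocyanate F4. The sodium salt of 15 (NaH, THF, as in step 7) adds to F4 to give the N-Boc thiourea F5. EDCI desulfurises F5 to the carbodiimide F6, which is intercepted in the same flask by the small and strongly nucleophilic methylamine. The route is rejoined at 18.

**Further compounds**

F1 | step 11 | C6 mesylate of carbinolamine 21 (10R, C6 epimers) | CNC(NC(=O)OC(C)(C)C)=N[C@]12CCCN1C(=O)c1cc(Br)c(Br)n1C2OS(C)(=O)=O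
F2 | step 6 | acyl hydrazide of 9 (R) | NNC(=O)[C@]1(CO[Si](C(C)C)(C(C)C)C(C)C)CCCN1C(=O)c1cc(Br)c(Br)[nH]1
F3 | step 6 | acyl azide of 9 (R) | [N-]=[N+]=NC(=O)[C@]1(CO[Si](C(C)C)(C(C)C)C(C)C)CCCN1C(=O)c1cc(Br)c(Br)[nH]1
F4 | step 8 | 2-isothiocyanato analogue of 13 (spatial arrangement of 13) | S=C=N[C@]1(CO[Si](C(C)C)(C(C)C)C(C)C)CCCN1C(=O)c1cc(Br)c(Br)[nH]1
F5 | step 8 | N-Boc thiourea on N9 (R) | CC(C)(C)OC(=O)NC(=S)N[C@]1(CO[Si](C(C)C)(C(C)C)C(C)C)CCCN1C(=O)c1cc(Br)c(Br)[nH]1
F6 | step 8 | N-Boc carbodiimide on N9 (R, formed and consumed in the flask) | CC(C)(C)OC(=O)N=C=N[C@]1(CO[Si](C(C)C)(C(C)C)C(C)C)CCCN1C(=O)c1cc(Br)c(Br)[nH]1
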